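**Retrosynthetic overview**
1. The target is a halim-5(10)-ene. Ring B (C5–C10) carries the adjacent pair C8 (methyl C17) and quaternary C9 (methyl C20, side chain C11–C16) beside the ring-fusion carbon C10, with oxygen at C6. This is the pattern a ring A 2-silyloxydiene leaves after a Diels–Alder reaction.
2. Key disconnection: C7–C8 and C9–C10, between diene C10=C5–C6(OTBS)=C7 (6) and the (E)-enal C8=C9(CHO) (17). The formyl carbon becomes C20.
3. Ring A is bought (2,2-dimethylcyclohexanone). Ring B is the only ring built, in the cycloaddition.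
4. After it: CHO to CH3, silyl enol ether to C5=C10 enone, C7 hydroxylation and acetylation, catalyst-controlled C6 reduction, desilylation.
5. Diene 6 comes from a Shapiro reaction, acylation and silylation. Enal 17 comes from (R)-linalool (C13 centre) by ozonolysis, phosphonium salt, ylide formylation and Wittig reaction with acetaldehyde.

Key step: step 10

Remark: atom numbers are those of the halimane skeleton (ring A = C1–C5, C10; ring B = C5–C10; C17 on C8; C20 on C9; C18/C19 on C4; side chain C11–C16 with C16 the methyl on C13). The (S)-configured catalyst in step 10 is assigned from the usual binding model for α-substituted enals; if the facial sense proved opposite, its enantiomer would be used.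

**Step 1**
Reactants: 1 2,2-dimethylcyclohexanone
Product: 2 (E)-N'-(2,2-dimethylcyclohexylidene)-2,4,6-tri(propan-2-yl)benzenesulfonohydrazide
Conditions: 2,4,6-triisopropylbenzenesulfonohydrazide, HCl (cat.), THF, rt
Reagents that add atoms: 2,4,6-tri(propan-2-yl)benzenesulfonohydrazide, CC(C)c1cc(C(C)C)c(c(C(C)C)c1)S(=O)(=O)NN
Why: acid-catalysed hydrazone formation; the sulfonyl group settles anti to the quaternary carbon and the ortho-isopropyl groups block aryl lithiation in the next step.

**Step 2**
Reactants: 2 the trisylhydrazone; 3 N-methoxy-N-methylacetamide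
Product: 5 1-(6,6-dimethylcyclohex-1-en-1-yl)ethan-1-one, via vinyllithium 4 (not isolated)
Conditions: n-BuLi (2.2 equiv), THF, −78 → 0 °C; then 3, −78 °C → rt; H2O
Reagents that add atoms: none
Why: Shapiro reaction (N–H then C6–H removal, loss of sulfinate and N2) gives the vinyllithium with the double bond away from the gem-dimethyl carbon, and acylation by the N-methoxy-N-methyl amide stops at the ketone because the chelated tetrahedral adduct survives until work-up (Weinreb ketone synthesis).

**Step 3**
Reactants: 5 1-(6,6-dimethylcyclohex-1-en-1-yl)ethan-1-one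
Product: 6 tert-butyl{[1-(6,6-dimethylcyclohex-1-en-1-yl)ethenyl]oxy}dimethylsilane
Conditions: TBSOTf, Et3N, CH2Cl2, 0 °C
Reagents that add atoms: tert-butyldimethylsilyl trifluoromethanesulfonate, CC(C)(C)[Si](C)(C)OS(=O)(=O)C(F)(F)F
Why: soft enolisation of a methyl enone (O-silylation, then removal of a methyl proton by the amine) is the standard way to a cross-conjugated 2-silyloxydiene.

**Step 4**
Reactants: 7 (R)-linalool
Product: 8 (3R)-3,7-dimethyl-3-(triethylsilyloxy)octa-1,6-diene
Conditions: TESOTf, 2,6-lutidine, CH2Cl2, −78 → 0 °C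
Reagents that add atoms: triethylsilyl trifluoromethanesulfonate, CC[Si](CC)(CC)OS(=O)(=O)C(F)(F)F
Why: silyl triflate silylation of a tertiary alcohol; the C13 centre is untouched and is carried unchanged to the target.

**Step 5**
Reactants: 8 the triethylsilyl ether of linalool
Product: 10 (4R)-4-methyl-4-(triethylsilyloxy)hex-5-en-1-ol, via aldehyde 9 (not isolated)
Conditions: O3 (1.0 equiv), pyridine, CH2Cl2, −78 °C; then NaBH4, MeOH, −78 → 0 °C
Reagents that add atoms: ozone, [O-][O+]=O
Why: ozonolysis picks the electron-rich trisubstituted alkene over the hindered vinyl group, pyridine turns the carbonyl oxide into the aldehyde without peroxide build-up, and NaBH4 reduces it in the same flask.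

**Step 6**
Reactants: 10 (4R)-4-methyl-4-(triethylsilyloxy)hex-5-en-1-ol
Product: 11 (3R)-6-iodo-3-methyl-3-(triethylsilyloxy)hex-1-ene
Conditions: I2, PPh3, imidazole, CH2Cl2, 0 °C → rt
Reagents that add atoms: iodine, II
Why: Appel-type iodination of a primary alcohol by SN2 displacement of the alkoxyphosphonium ion; imidazole buffers the acid so the silyl ether survives.

**Step 7**
Reactants: 11 the primary iodide
Product: 12 [(4R)-4-methyl-4-(triethylsilyloxy)hex-5-en-1-yl]triphenylphosphonium iodide
Conditions: PPh3, iPr2NEt (0.1 equiv), MeCN, 82 °C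
Reagents that add atoms: triphenylphosphine, c1ccc(cc1)P(c1ccccc1)c1ccccc1
Why: SN2 quaternisation of triphenylphosphine by a primary iodide under neutral conditions.

**Step 8**
Reactants: 12 the phosphonium iodide; 13 ethyl formate
Product: 15 (5R)-5-methyl-5-(triethylsilyloxy)-2-(triphenylphosphoranylidene)hept-6-enal, via phosphorus ylide 14 (not isolated)
Conditions: KOtBu (1.2 equiv), THF, 0 °C; then HCO2Et, 0 °C → rt
Reagents that add atoms: none
Why: C-acylation of a non-stabilised ylide by a formate ester, the released alkoxide removing the now acidic proton, gives the isolable formyl-stabilised ylide in which the ylide carbon is the future C9 and the formyl carbon the future C20.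

**Step 9**
Reactants: 15 the formyl-stabilised ylide; 16 acetaldehyde
Product: 17 (2E,5R)-2-ethylidene-5-methyl-5-(triethylsilyloxy)hept-6-enal
Conditions: CH3CHO (5 equiv), toluene, 90 °C, sealed tube
Reagents that add atoms: none
Why: Wittig reaction of a carbonyl-stabilised ylide is E-selective, placing the new methyl (C17) trans to the formyl group and cis to the side chain.

**Step 10**
Reactants: 6 the ring A silyloxydiene; 17 the (E)-enal
Product: 18 (8R,9S,10S,13R)-6-(tert-butyldimethylsilyloxy)-13-(triethylsilyloxy)halima-5,14-dien-20-al (formyl on C9, C17 cis to the side chain, C10–H cis to formyl; drawn as the formyl-exo adduct)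
Conditions: (S)-1-(2-methylphenyl)-3,3-diphenyltetrahydro-1H,3H-pyrrolo[1,2-c][1,3,2]oxazaborole N-protonated by HN(SO2CF3)2 (20 mol%; made from (S)-α,α-diphenylprolinol, tri(o-tolyl)boroxine, then HN(SO2CF3)2), CH2Cl2, −78 → −40 °C; Et3N quench
Reagents that add atoms: none
Why: Proposed new method: the cationic boron centre binds the formyl oxygen of 17 (formyl C–H held against the catalyst ring oxygen) and lowers the LUMO of the s-trans enal, so that the silyl enol ether terminus C7 of 6 bonds to the β-carbon C8 and ring carbon C10 to the α-carbon C9 in a concerted, asynchronous [4+2] cycloaddition. The closest known reaction type is the oxazaborolidinium-catalysed Diels–Alder addition of 2-silyloxydienes to α-substituted acroleins; this case adds a β-methyl group on the dienophile and a ring substituent on the diene terminus, which is why it is put forward as an extension. Ring B (C5–C10) is closed by this intermolecular cycloaddition across C7 and C10 of the diene, and the new double bond appears as the C5=C6 silyl enol ether. C8 and C9 are fixed relative to each other by the E geometry of 17 (suprafacial addition keeps C17 cis to C11 and trans to C20), and in the absolute sense by the catalyst, whose aryl group covers one enal face and leaves open the face from which C20, C8 and C11 run clockwise at C9, the one the target needs; C10 follows from the exo or endo approach and is erased in step 14. The step needs regioselectivity, which the 2-silyloxy group secures through the large HOMO coefficient at C7, and enough reactivity at a hindered dienophile, which the s-cis preference imposed on 6 by the C4 gem-dimethyl group and the strongly activating cationic Lewis acid should provide.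

**Step 11**
Reactants: 18 the cycloadduct aldehyde
Product: 19 (8R,9S,10R,13R)-6-(tert-butyldimethylsilyloxy)-13-(triethylsilyloxy)halima-5,14-dien-20-ol
Conditions: NaBH4, THF/EtOH, 0 °C
Reagents that add atoms: none
Why: chemoselective borohydride reduction of the aldehyde; the silyl enol ether and silyl ether are inert, and C9 has no α-hydrogen to epimerise.

**Step 12**
Reactants: 19 the C20 alcohol
Product: 21 O-[(8R,9S,10R,13R)-6-(tert-butyldimethylsilyloxy)-13-(triethylsilyloxy)halima-5,14-dien-20-yl] S-methyl carbonodithioate, via sodium xanthate 20 (not isolated)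
Conditions: NaH, imidazole (cat.), THF, 0 °C → rt; CS2; MeI
Reagents that add atoms: carbon disulfide, S=C=S; iodomethane, CI
Why: xanthate formation (alkoxide addition to CS2, then S-methylation) under basic conditions that leave the silyl enol ether intact.

**Step 13**
Reactants: 21 the S-methyl xanthate
Product: 22 (8R,9R,10R,13R)-6-(tert-butyldimethylsilyloxy)-13-(triethylsilyloxy)halima-5,14-diene
Conditions: Bu3SnH, 1,1'-azobis(cyclohexanecarbonitrile), xylene, 140 °C
Reagents that add atoms: none
Why: Barton–McCombie deoxygenation turns C20 into the methyl group; the neopentyl xanthate has no β-hydrogen for thermal elimination, and the primary C20 radical has no fast rearrangement open while C5=C6 is still a silyl enol ether, which is why this precedes step 14.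

**Step 14**
Reactants: 22 the C20-methyl silyl enol ether
Product: 23 (8R,9R,13R)-13-(triethylsilyloxy)halima-5(10),14-dien-6-one
Conditions: Pd(OAc)2 (1.2 equiv), MeCN, 40 °C
Reagents that add atoms: none
Why: Saegusa oxidation: silicon is exchanged for palladium to give the enolate bound at C5, and β-hydride elimination can only take the C10 hydrogen (C4 is quaternary), so the C5=C10 enone forms and the C10 centre disappears.

**Step 15**
Reactants: 23 the enone
Product: 25 (7R,8S,9R,13R)-7-hydroxy-13-(triethylsilyloxy)halima-5(10),14-dien-6-one, via potassium dienolate 24 (not isolated)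
Conditions: KN(SiMe3)2, THF, −78 °C; 2-(phenylsulfonyl)-3-phenyloxaziridine, −78 °C; AcOH
Reagents that add atoms: 2-(phenylsulfonyl)-3-phenyloxaziridine, O=S(=O)(c1ccccc1)N1OC1c1ccccc1
Why: kinetic α'-deprotonation at C7 and enolate hydroxylation by the N-sulfonyloxaziridine; oxygen should arrive on the C7 face opposite the C17 methyl and the C9 side chain, giving the 7-hydroxyl trans to C17, which is also the equatorial, more stable arrangement.

**Step 16**
Reactants: 25 the 7-hydroxy enone
Product: 26 (7R,8S,9R,13R)-6-oxo-13-(triethylsilyloxy)halima-5(10),14-dien-7-yl acetate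
Conditions: Ac2O, pyridine, DMAP (cat.), CH2Cl2, 0 °C → rt
Reagents that add atoms: acetic anhydride, CC(=O)OC(C)=O
Why: DMAP-catalysed acetylation of the secondary alcohol; the C7 configuration is kept, being the thermodynamically preferred one.

**Step 17**
Reactants: 26 the 7-acetoxy enone
Product: 27 (6S,7R,8S,9R,13R)-6-hydroxy-13-(triethylsilyloxy)halima-5(10),14-dien-7-yl acetate
Conditions: (S)-1-methyl-3,3-diphenyltetrahydro-1H,3H-pyrrolo[1,2-c][1,3,2]oxazaborole (0.5 equiv), catecholborane, toluene, −78 → −40 °C; MeOH
Reagents that add atoms: none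
Why: CBS reduction with the alkenyl carbon C5 as the large group; the (S)-catalyst should deliver hydride to the C6 face that carries C17, giving the pseudoaxial 6-hydroxyl cis to the 7-acetate, whereas a small uncatalysed hydride would be expected to add axially and give the C6 epimer.

**Step 18**
Reactants: 27 the triethylsilyl ether of the target
Product: 28 (6S,7R,8S,9R,13R)-6,13-dihydroxyhalima-5(10),14-dien-7-yl acetate (target)
Conditions: HF·pyridine, pyridine, THF, 0 °C → rt
Reagents that add atoms: none
Why: fluoride-driven desilylation cleaves only the Si–O bond under buffered, weakly acidic conditions, so neither allylic C–O bond ionises and the acetate does not migrate.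

**Compound list**
1 | 2,2-dimethylcyclohexanone | CC1(C)CCCCC1=O | starting material
2 | (E)-N'-(2,2-dimethylcyclohexylidene)-2,4,6-tri(propan-2-yl)benzenesulfonohydrazide | CC(C)c1cc(C(C)C)c(c(C(C)C)c1)S(=O)(=O)N/N=C1\CCCCC1(C)C | intermediate
3 | N-methoxy-N-methylacetamide | CON(C)C(C)=O | starting material
4 | (6,6-dimethylcyclohex-1-en-1-yl)lithium (formed in the flask) | [Li]C1=CCCCC1(C)C | intermediate
5 | 1-(6,6-dimethylcyclohex-1-en-1-yl)ethan-1-one | CC(=O)C1=CCCCC1(C)C | intermediate
6 | tert-butyl{[1-(6,6-dimethylcyclohex-1-en-1-yl)ethenyl]oxy}dimethylsilane | C=C(O[Si](C)(C)C(C)(C)C)C1=CCCCC1(C)C | intermediate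
7 | (R)-linalool | C=C[C@](C)(O)CCC=C(C)C | starting material
8 | (3R)-3,7-dimethyl-3-(triethylsilyloxy)octa-1,6-diene | C=C[C@](C)(O[Si](CC)(CC)CC)CCC=C(C)C | intermediate
9 | (4R)-4-methyl-4-(triethylsilyloxy)hex-5-enal (formed in the flask) | C=C[C@](C)(O[Si](CC)(CC)CC)CCC=O | intermediate
10 | (4R)-4-methyl-4-(triethylsilyloxy)hex-5-en-1-ol | C=C[C@](C)(O[Si](CC)(CC)CC)CCCO | intermediate
11 | (3R)-6-iodo-3-methyl-3-(triethylsilyloxy)hex-1-ene | C=C[C@](C)(O[Si](CC)(CC)CC)CCCI | intermediate
12 | [(4R)-4-methyl-4-(triethylsilyloxy)hex-5-en-1-yl]triphenylphosphonium iodide | C=C[C@](C)(O[Si](CC)(CC)CC)CCC[P+](c1ccccc1)(c1ccccc1)c1ccccc1.[I-] | intermediate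
13 | ethyl formate | CCOC=O | starting material
14 | [(4R)-4-methyl-4-(triethylsilyloxy)hex-5-en-1-ylidene]triphenylphosphorane (formed in the flask) | C=C[C@](C)(O[Si](CC)(CC)CC)CCC=P(c1ccccc1)(c1ccccc1)c1ccccc1 | intermediate
15 | (5R)-5-methyl-5-(triethylsilyloxy)-2-(triphenylphosphoranylidene)hept-6-enal | C=C[C@](C)(O[Si](CC)(CC)CC)CCC(C=O)=P(c1ccccc1)(c1ccccc1)c1ccccc1 | intermediate
16 | acetaldehyde | CC=O | starting material
17 | (2E,5R)-2-ethylidene-5-methyl-5-(triethylsilyloxy)hept-6-enal | C/C=C(/C=O)CC[C@@](C)(O[Si](CC)(CC)CC)C=C | intermediate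
18 | (8R,9S,10S,13R)-6-(tert-butyldimethylsilyloxy)-13-(triethylsilyloxy)halima-5,14-dien-20-al | C=C[C@](C)(O[Si](CC)(CC)CC)CC[C@@]1(C=O)[C@H]2CCCC(C)(C)C2=C(O[Si](C)(C)C(C)(C)C)C[C@H]1C | intermediate
19 | (8R,9S,10R,13R)-6-(tert-butyldimethylsilyloxy)-13-(triethylsilyloxy)halima-5,14-dien-20-ol | C=C[C@](C)(O[Si](CC)(CC)CC)CC[C@@]1(CO)[C@H]2CCCC(C)(C)C2=C(O[Si](C)(C)C(C)(C)C)C[C@H]1C | intermediate
20 | sodium O-[(8R,9S,10R,13R)-6-(tert-butyldimethylsilyloxy)-13-(triethylsilyloxy)halima-5,14-dien-20-yl] carbonodithioate (formed in the flask) | C=C[C@](C)(O[Si](CC)(CC)CC)CC[C@@]1(COC(=S)[S-])[C@H]2CCCC(C)(C)C2=C(O[Si](C)(C)C(C)(C)C)C[C@H]1C.[Na+] | intermediate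
21 | O-[(8R,9S,10R,13R)-6-(tert-butyldimethylsilyloxy)-13-(triethylsilyloxy)halima-5,14-dien-20-yl] S-methyl carbonodithioate | C=C[C@](C)(O[Si](CC)(CC)CC)CC[C@@]1(COC(=S)SC)[C@H]2CCCC(C)(C)C2=C(O[Si](C)(C)C(C)(C)C)C[C@H]1C | intermediate
22 | (8R,9R,10R,13R)-6-(tert-butyldimethylsilyloxy)-13-(triethylsilyloxy)halima-5,14-diene | C=C[C@](C)(O[Si](CC)(CC)CC)CC[C@@]1(C)[C@H]2CCCC(C)(C)C2=C(O[Si](C)(C)C(C)(C)C)C[C@H]1C | intermediate
23 | (8R,9R,13R)-13-(triethylsilyloxy)halima-5(10),14-dien-6-one | C=C[C@](C)(O[Si](CC)(CC)CC)CC[C@@]1(C)C2=C(C(=O)C[C@H]1C)C(C)(C)CCC2 | intermediate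
24 | potassium (8R,9R,13R)-13-(triethylsilyloxy)halima-5(10),6,14-trien-6-olate (formed in the flask) | C=C[C@](C)(O[Si](CC)(CC)CC)CC[C@@]1(C)C2=C(C([O-])=C[C@H]1C)C(C)(C)CCC2.[K+] | intermediate
25 | (7R,8S,9R,13R)-7-hydroxy-13-(triethylsilyloxy)halima-5(10),14-dien-6-one | C=C[C@](C)(O[Si](CC)(CC)CC)CC[C@@]1(C)C2=C(C(=O)[C@H](O)[C@H]1C)C(C)(C)CCC2 | intermediate
26 | (7R,8S,9R,13R)-6-oxo-13-(triethylsilyloxy)halima-5(10),14-dien-7-yl acetate | C=C[C@](C)(O[Si](CC)(CC)CC)CC[C@@]1(C)C2=C(C(=O)[C@H](OC(C)=O)[C@H]1C)C(C)(C)CCC2 | intermediate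
27 | (6S,7R,8S,9R,13R)-6-hydroxy-13-(triethylsilyloxy)halima-5(10),14-dien-7-yl acetate | C=C[C@](C)(O[Si](CC)(CC)CC)CC[C@@]1(C)C2=C([C@H](O)[C@H](OC(C)=O)[C@H]1C)C(C)(C)CCC2 | intermediate
28 | (6S,7R,8S,9R,13R)-6,13-dihydroxyhalima-5(10),14-dien-7-yl acetate | C=C[C@](C)(O)CC[C@@]1(C)C2=C([C@H](O)[C@H](OC(C)=O)[C@H]1C)C(C)(C)CCC2 | target

**Step count and risks**
Total: 18 steps. Longest linear sequence: 15 steps (steps 4–18, from (R)-linalool); the diene arm is steps 1–3.

Step 10 (most likely to fail): the cycloaddition may stall because of crowding at the forming C9–C10 bond, may be diverted to open-chain Mukaiyama-type addition with silyl transfer, or may discriminate the enal faces poorly. Fallback, by known chemistry, from 6 and 17: the cycloaddition is run with an achiral aluminium Lewis acid (Me2AlCl, CH2Cl2, −78 → −20 °C), an established way to join 2-silyloxydienes to α,β-disubstituted enals. Both enal faces then react, and because 17 already carries the C13 centre the products are diastereomers, 18 and the adduct with inverted C8, C9 and C10 centres, (8S,9R,10R,13R)-6-(tert-butyldimethylsilyloxy)-13-(triethylsilyloxy)halima-5,14-dien-20-al F1. Chromatography (if need be after step 11, as the alcohols) returns 18 to the route. Catalyst control is replaced by separation through the linalool-derived centre, at the cost of half the material.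

Step 14: silicon-to-palladium exchange and β-hydride elimination at the congested ring-fusion carbon C5 may be slow, so that protodesilylation to the saturated ketone competes. Fallback from 22: bromination of the silyl enol ether with N-bromosuccinimide (THF, −78 → 0 °C) gives 5-bromo-13-(triethylsilyloxy)halim-14-en-6-one F2 (either C5 epimer), and dehydrobromination with Li2CO3/LiBr in DMF at 120 °C, where only the C10 hydrogen is available, returns the route at 23.

Step 17: hydride delivery to C6 may follow the substrate's torsional preference against the catalyst (mismatched facial selectivity), or the hindered ketone may react sluggishly. Fallback from 23, bypassing steps 15–17: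
- Kinetic enolate triflation (KN(SiMe3)2, PhNTf2, THF, −78 °C) gives (8R,9R,13R)-13-(triethylsilyloxy)halima-5(10),6,14-trien-6-yl trifluoromethanesulfonate F3.
- Reduction (Pd(OAc)2, PPh3, Bu3N, HCO2H, DMF, 60 °C) gives (8R,9R,13R)-13-(triethylsilyloxy)halima-5(10),6,14-triene F4.
- Dihydroxylation of the ring diene's disubstituted C6=C7 bond (OsO4 cat., N-methylmorpholine N-oxide, acetone/H2O), from the face opposite C17 and the side chain, gives (6S,7R,8S,9R,13R)-13-(triethylsilyloxy)halima-5(10),14-diene-6,7-diol F5. The vinyl group beside the quaternary silyloxy carbon should react more slowly.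
- Acetylation of the less hindered equatorial C7 hydroxyl (Ac2O, pyridine, 0 °C) returns the route at 27.

The cis relationship of the two oxygens is then set by the osmylation.

**Further compounds**
F1 | step 10 | (8S,9R,10R,13R)-6-(tert-butyldimethylsilyloxy)-13-(triethylsilyloxy)halima-5,14-dien-20-al | C=C[C@](C)(O[Si](CC)(CC)CC)CC[C@]1(C=O)[C@@H]2CCCC(C)(C)C2=C(O[Si](C)(C)C(C)(C)C)C[C@@H]1C
F2 | step 14 | 5-bromo-13-(triethylsilyloxy)halim-14-en-6-one (C8, C9, C10, C13 as in 22; C5 either epimer) | C=C[C@](C)(O[Si](CC)(CC)CC)CC[C@@]1(C)[C@H]2CCCC(C)(C)C2(Br)C(=O)C[C@H]1C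
F3 | step 17 | (8R,9R,13R)-13-(triethylsilyloxy)halima-5(10),6,14-trien-6-yl trifluoromethanesulfonate | C=C[C@](C)(O[Si](CC)(CC)CC)CC[C@@]1(C)C2=C(C(OS(=O)(=O)C(F)(F)F)=C[C@H]1C)C(C)(C)CCC2
F4 | step 17 | (8R,9R,13R)-13-(triethylsilyloxy)halima-5(10),6,14-triene | C=C[C@](C)(O[Si](CC)(CC)CC)CC[C@@]1(C)C2=C(C=C[C@H]1C)C(C)(C)CCC2
F5 | step 17 | (6S,7R,8S,9R,13R)-13-(triethylsilyloxy)halima-5(10),14-diene-6,7-diol | C=C[C@](C)(O[Si](CC)(CC)CC)CC[C@@]1(C)C2=C([C@H](O)[C@H](O)[C@H]1C)C(C)(C)CCC2
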